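The pitfall with these runs was to read a fall of the substrate peak as target made. In Wednesday's run substrate had lost 47.9% by the last reading, but target stood at 10.1%. The two peaks also count differently: substrate is read free, target in all its forms.

| setting | Wednesday's | Sunday's | birch | alder | ash | cedar |
|---|---|---|---|---|---|---|
| substrate | 0.050 M | 0.20 M | 0.10 M | 0.10 M | 0.10 M | 0.10 M |
| first nucleophile | 0.90 equiv | 0.90 equiv | 0.900 equiv | 0.900 equiv | 0.900 equiv | 0.900 equiv |
| second nucleophile | 1.1 equiv | 1.1 equiv | 1.10 equiv | 1.10 equiv | 1.10 equiv | 1.10 equiv |
| temperature | 30 °C | 52 °C |  | 60 °C | 40 °C | 20 °C |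
| remark | run made earlier | run made earlier | at 60 °C until 80 s, from then on at 20 °C |  |  |  |
| time |  |  | 6.0 min | 6.0 min | 6.0 min | 6.0 min |

| run | time / min | target / % | substrate / % |
|---|---|---|---|
| Wednesday's | 2.00 | 1.1 | 96.6 |
| Wednesday's | 4.00 | 0 | 93.4 |
| Wednesday's | 8.00 | 4.9 | 86.2 |
| Wednesday's | 20.0 | 6.8 | 67.8 |
| Wednesday's | 40.0 | 10.1 | 52.1 |
| Sunday's | 0.500 | 2.1 | 89.1 |
| Sunday's | 1.00 | 2.2 | 76.5 |
| Sunday's | 2.00 | 4.9 | 64.0 |
| Sunday's | 4.00 | 8.9 | 43.3 |
| Sunday's | 8.00 | 11.6 | 24.8 |

(each reading ± 1 percentage point)

- the numbers in the tables scatter with a standard deviation of 1 percentage point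
- a reading or a percentage of target counts all its forms, free or not
- a reading of substrate is of its free form alone

1. which flask leads in amount of target, in percent of the substrate charged ("all alike" within 1.5 percentage points) (birch / alder / ash / cedar / all alike)
2. how much target is there at the end, in percent of the substrate charged: birch
3. how much target is there at the end, in percent of the substrate charged: alder
4. how much target is there at the end, in percent of the substrate charged: ash
5. how much target is there at the end, in percent of the substrate charged: cedar

So I reckoned with a ratio, not with the substrate peak. Sunday's last reading, 11.6% of target against 75.2% of substrate gone, gave 15.4%. This is the capture share, target in all its forms per substrate gone from the free peak, the usual yield on conversion. Wednesday's gave 21.1%, higher, but that run differed in both temperature and concentration. I carried Sunday's value to alder, which was hotter but at half the concentration and stopped at 6.0 min. I took alder to lose about what Sunday's lost, so my own figure for alder was about 11.6%, and I expected it to lead.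

The forecast named alder as leader, with 4.7% in birch, 8% in alder, 5.9% in ash and 3.1% in cedar. Its ground was that target forms “at a near-constant share of substrate consumed”, and for alder it took about 60% conversion and a share of 13%. Its figure for alder stood lower than my own.

The flasks gave alder as leader, with 6.23% in birch, 13.4% in alder, 4.77% in ash and 0.516% in cedar.

    substrate + target → side product (k = 0.0450 /M/s, Ea = 79.0 kJ/mol)
    first nucleophile + intermediate → target (k = 0.500 /M/s, Ea = 39.0 kJ/mol)
    intermediate → solvolysis product (k = 0.0490 /s, Ea = 93.0 kJ/mol)
    substrate → intermediate (k = 0.00210 /s, Ea = 89.0 kJ/mol)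
    second nucleophile + intermediate → other capture product (k = 0.140 /M/s, Ea = 68.0 kJ/mol)
    substrate + target ⇌ idle adduct, settled at all times (K = 68.0 /M, ΔH = 12.0 kJ/mol)
    2 substrate → self-condensation product (k = 0.0120 /M/s, Ea = 48.0 kJ/mol)
    (constants at 60 °C)

Alder converted 74.7%, idle adduct counted as converted, so its capture share came to 17.9%, where the forecast had 13% and I had 15.4%. At the end of those 6.0 min alder held 25.3% of its substrate, and 83% of the charged first nucleophile stood unbound. In cedar, just after the start, self-condensation used substrate 8.6 times as fast as the turning into intermediate, and the end held 7.42% of self-condensation product, with a capture share of 5.91%.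

A repeat of cedar at 45 °C lost 41.2% of its substrate, so the capture share gives 6.34% of target there. The computed flask holds 6.95%.

The earlier runs and the new flask stem from a simulated flask from invented constants.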